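**Route to CNP0330767.1 (target 32): quinone ring grown from a methoxycyclobutenedione and a chain-bearing alkenyl bromide**

Ring atoms are numbered as in the target (C1 carbonyl, C2 methoxy, C3 hydrogen, C4 carbonyl, C5 methyl, C6 chain); chain atoms are primed (C1' to C17').

## Analysis of the target

Target 32 is a 1,4-benzoquinone in which all four non-carbonyl ring positions differ: C2 carries methoxy, C3 hydrogen, C5 methyl and C6 a seventeen-carbon chain. The C1 carbonyl therefore lies between the methoxy carbon and the chain carbon, and the C4 carbonyl between C3–H and the methyl carbon. The chain has eight methylene groups (C1' to C8'), methyl branches at C9', C11', C13' and C15', and an ethyl terminus (C16', C17'). The four stereocentres (9'R,11'R,13'S,15'S) are all syn to their neighbours; the change of descriptor in mid-chain is a CIP effect only. They are separated by methylene groups, carry no heteroatom and lie far from the ring, so nothing in the molecule can direct their formation and stereoisomers would be almost impossible to separate. The quinone is the sensitive part (electrophilic at C3, open to addition–elimination at C2, easily reduced, unstable to strong base), so it is best revealed last from its hydroquinone. The synthesis is hard on two counts: a stereotetrad without functional handles, and a fully differentiated quinone that substitution of an electron-rich arene serves poorly, because two free positions of similar reactivity would compete. The strategy rests on the fact that the ring divides into a four-carbon unit C1–C2–C3–C4, which holds both oxygens, the methoxy group and the hydrogen and is a methoxycyclobutenedione, and a two-carbon unit C5–C6, which holds the methyl group and the chain and is a trisubstituted alkene.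

## Retrosynthetic reasoning

**32 to 31.** No skeletal bond is cut; the quinone is taken back to hydroquinone 31. This keeps the electrophilic quinone away from every organometallic reagent. The forward reaction only has to remove two electrons under neutral conditions.

**31 to 23 and 26.** The bonds C1–C6 and C4–C5 are cut. This divides the ring into dione 26 (C1 to C4, with both oxygens, methoxy and hydrogen already on the right carbons) and the alkene carbons of bromide 23 (C5 with methyl, C6 with the chain). Cutting the ring–chain bond C6–C1' instead would require a regiodefined, fully substituted arene as coupling partner, which is the very problem to be avoided. Forward, the alkenyllithium 27 from 23 has to attack the carbonyl of 26 next to the methoxy-bearing carbon; adduct 28 has to open with hydroxyl outward to dienylketene 29; and 29 has to close to 30 and enolise.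

**26 to 25 to 24.** No carbon–carbon bond is cut. The C3–H of 26 is traced to a hydride delivered to one carbonyl of the symmetrical diester 24, followed by loss of one methoxy group from 25 with carbonyl transposition. The gain is a purchasable, symmetrical C4 source; the forward steps have to stop at single reduction.

**23 to 20 and 21 (through 22).** The bond C6–C1' is cut. This leaves the whole chain as a primary alkylzinc reagent 22, made from iodide 20, and the alkene as the commercial three-carbon geminal dibromide 21. The geometry of 23 follows from which of the two bromines reacts. The forward coupling has to stop after one substitution.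

**20 to 19 to 16 and 17 (through 18).** After a halide exchange, the bond C6'–C7' is cut. It separates the stereodefined block C7' to C17' from an achiral six-carbon linker. The cut is placed here because C7' is the carbonyl carbon left by the last homologation cycle and the derived tosylate 16 is unbranched at its β-carbon. The forward reaction joins two sp3 carbons and must leave the terminal chloride alone.

**16 to 15 to 14.** Functional-group changes only: sulfonate from alcohol, alcohol from thioester.

**14 back to 3 (reagent 2 from 1).** The four C–CH3 bonds at C9', C11', C13' and C15' are cut one at a time, each alternating with a two-carbon homologation (13, 10, 7) that places the next β-carbon. Each centre is made at the β-carbon of an enethioate by a chiral catalyst whose facial preference does not depend on the centres already present. One ligand enantiomer used four times should therefore give the all-syn array, and every intermediate (5, 8, 11, 14) can be checked. The ethyl terminus is present from acid 3 onward.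

## Alternatives that were turned down

**Alternative 1:** The two outer methyl groups are removed together (bonds C9'–CH3 and C15'–CH3), using the fact that the C9'–C15' tetrad, without its two different ends, has a mirror plane through C12'.
- Forward key step: bis-enoate A2 has syn inner methyl groups (the future C11' and C13') and is chiral only through its two different ester groups. A methylcuprate, accelerated by a silyl chloride, adds to both β-carbons in one operation to give diester A1, each new centre set syn to the nearest methyl by 1,3-induction.
- For: two stereocentres per operation, a core obtainable from a simple cis-disubstituted ring, and a short count for the tetrad.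
- Against: the induction is relayed across a methylene group in an open chain and rests on conformational bias alone, so each end gives some anti isomer, the errors multiply, and the by-products are diastereomers with identical functionality. The sense in which the two ester groups sit on the meso core fixes the absolute configuration and needs its own enantioselective desymmetrisation. Afterwards one carboxyl carbon must be reduced to the C17' methyl and the other extended by the C1'–C6' linker, at the cost of several redox steps.
- Comparison: in stereocentres per step A1 is the stronger plan. The chosen route offers centres made and checked one at a time under catalyst control, an ethyl terminus present from the start, and it spends its one non-routine step on the quinone, which Alternative 1 does not address.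

**Alternative 2:** All four branch-forming bonds (C15'–C16', C13'–C14', C11'–C12', C9'–C10') are cut at once; the tetrad is treated as an isotactic tetramer of propene A4 grown on an ethyl group supplied by diethylzinc A5.
- Forward key step: a single-enantiomer, C2-symmetric ansa-zirconocene dichloride activated by an aluminoxane inserts A4 four times in 1,2-fashion while the chains shuttle between zirconium and zinc; oxidative cleavage of the C8'–Zn bond gives alcohol A3.
- For: feedstock starting materials, the correct ethyl terminus, the all-syn relationship as the natural outcome of enantiomorphic site control, and one step for the tetrad against eight here. On step economy this alternative is clearly stronger.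
- Against: chain length is statistical, so A3 is one member of a series of homologues. Facial control of the first insertions into a short alkyl chain is weaker than in polymer growth, and each misinsertion gives an inseparable diastereomer. Oxidation of zinc alkyls is not clean. The hydroxyl of A3 sits next to the C9' stereocentre, so the later seven-carbon extension must occur at a β-branched carbon.
- Comparison: the chosen route offers, for its greater length, one defined compound after every step and a stereochemical purity that rests on four separately verifiable reactions.

**Alternative 3:** The bonds C6–C1' and C5–CH3 are cut on a preformed six-membered ring, quinone monoketal A6, in which C1 is masked as its dimethyl ketal.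
- Forward key step: the chain, as the organocopper reagent derived from iodide 20 and activated by a silyl chloride, adds to the only unsubstituted enone β-carbon of A6. The silyl enol ether is converted into the lithium enolate and methylated with a methyl halide in the same flask to give A7; ketal hydrolysis, enolisation and oxidation would then lead to 32.
- For: the ring comes from an inexpensive aromatic compound, iodide 20 is used directly without the alkenyl unit or the C4 dione, the methoxy group deactivates the other β-position, and the end game is about one step shorter. In convergence this alternative is at least as strong as the chosen one.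
- Against: the carbon to be attacked lies next to the fully substituted ketal carbon. Organocopper reagents tend to transfer an electron to quinone monoketals, which then lose methoxide and aromatise. The valuable chain is needed in excess as the nucleophile. Methylation of the regenerated enolate competes with proton transfer, O-alkylation and double alkylation.
- Comparison: the chosen route places every ring substituent by connectivity, needs only two selectivities that are inherent in the methoxycyclobutenone, and uses the chain in a clean halogen–lithium exchange and carbonyl addition.

Key step: step 17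

Assumption: the (S,RP) enantiomer of the ferrocenyl diphosphine CpFe[C5H3(PPh2)CH(Me)PCy2] (Josiphos; (S)-1-[(RP)-2-(diphenylphosphino)ferrocenyl]ethyldicyclohexylphosphine) is taken as the one whose CuBr complex adds methyl to the enethioate face that gives (3S)-5; should the sense be the reverse, the (R,SP) enantiomer is used in steps 3, 5, 7 and 9 and nothing else changes.

## Steps

Step 1
Reactants: 1 2-(diethoxyphosphoryl)acetic acid
Product: 2 S-ethyl 2-(diethoxyphosphoryl)ethanethioate
Conditions: EtSH, DCC, DMAP (cat.), CH2Cl2, 0 °C → rt
Reagents that add atoms: ethanethiol, CCS
Why: Steglich-type thioesterification; the acylpyridinium formed with DMAP is captured by the thiol and the phosphonate is inert.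

Step 2
Reactants: 3 (2E)-pent-2-enoic acid
Product: 4 S-ethyl (2E)-pent-2-enethioate
Conditions: EtSH, DCC, DMAP (cat.), CH2Cl2, 0 °C → rt
Reagents that add atoms: ethanethiol, CCS
Why: Steglich thioesterification of the conjugated acid; low temperature and catalytic DMAP should keep thiol conjugate addition in check, and the E geometry of the purchased acid is retained.

Step 3
Reactants: 4 S-ethyl (2E)-pent-2-enethioate
Product: 5 S-ethyl (3S)-3-methylpentanethioate
Conditions: MeMgBr, CuBr·SMe2 (1 mol%), (S,RP)-CpFe[C5H3(PPh2)CH(Me)PCy2] (1.2 mol%), t-BuOMe, −75 °C
Reagents that add atoms: methylmagnesium bromide, C[Mg]Br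
Why: Copper-catalysed enantioselective conjugate addition of a Grignard reagent to an α,β-unsaturated thioester; the chiral diphosphine–copper complex delivers methyl to one face of the enethioate and so sets C3 (the future C15') as S under catalyst control.

Step 4
Reactants: 5 S-ethyl (3S)-3-methylpentanethioate; 2 S-ethyl 2-(diethoxyphosphoryl)ethanethioate
Product: 7 S-ethyl (2E,5S)-5-methylhept-2-enethioate, via (3S)-3-methylpentanal 6 (not isolated)
Conditions: i-Bu2AlH (1.1 equiv), CH2Cl2, −78 °C; aq. potassium sodium tartrate; dried solution of 6 added to 2/n-BuLi, THF, 0 °C → rt
Reagents that add atoms: none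
Why: The thioester stops at the aldehyde because the aluminium hemithioacetal survives until work-up; Horner–Wadsworth–Emmons olefination with the lithium anion of 2 then gives the E enethioate. The stereocentre is β to the carbonyl and cannot epimerise, and the volatile aldehyde 6 is never concentrated.

Step 5
Reactants: 7 S-ethyl (2E,5S)-5-methylhept-2-enethioate
Product: 8 S-ethyl (3S,5S)-3,5-dimethylheptanethioate
Conditions: MeMgBr, CuBr·SMe2 (1 mol%), (S,RP)-CpFe[C5H3(PPh2)CH(Me)PCy2] (1.2 mol%), t-BuOMe, −75 °C
Reagents that add atoms: methylmagnesium bromide, C[Mg]Br
Why: Second copper-catalysed conjugate addition with the same ligand enantiomer; catalyst control should override the remote C5 centre and give the 3,5-syn product, setting the future C13'.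

Step 6
Reactants: 8 S-ethyl (3S,5S)-3,5-dimethylheptanethioate; 2 S-ethyl 2-(diethoxyphosphoryl)ethanethioate
Product: 10 S-ethyl (2E,5S,7S)-5,7-dimethylnon-2-enethioate, via (3S,5S)-3,5-dimethylheptanal 9 (not isolated)
Conditions: i-Bu2AlH (1.1 equiv), CH2Cl2, −78 °C; aq. potassium sodium tartrate; dried solution of 9 added to 2/n-BuLi, THF, 0 °C → rt
Reagents that add atoms: none
Why: Partial reduction of the thioester and Horner–Wadsworth–Emmons olefination as in step 4; neither stereocentre is α to a carbonyl at any stage.

Step 7
Reactants: 10 S-ethyl (2E,5S,7S)-5,7-dimethylnon-2-enethioate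
Product: 11 S-ethyl (3S,5S,7S)-3,5,7-trimethylnonanethioate
Conditions: MeMgBr, CuBr·SMe2 (1 mol%), (S,RP)-CpFe[C5H3(PPh2)CH(Me)PCy2] (1.2 mol%), t-BuOMe, −75 °C
Reagents that add atoms: methylmagnesium bromide, C[Mg]Br
Why: Third catalyst-controlled conjugate addition; the same ligand enantiomer should again place the new methyl syn to its neighbour, setting the future C11'.

Step 8
Reactants: 11 S-ethyl (3S,5S,7S)-3,5,7-trimethylnonanethioate; 2 S-ethyl 2-(diethoxyphosphoryl)ethanethioate
Product: 13 S-ethyl (2E,5S,7S,9S)-5,7,9-trimethylundec-2-enethioate, via (3S,5S,7S)-3,5,7-trimethylnonanal 12 (not isolated)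
Conditions: i-Bu2AlH (1.1 equiv), CH2Cl2, −78 °C; aq. potassium sodium tartrate; dried solution of 12 added to 2/n-BuLi, THF, 0 °C → rt
Reagents that add atoms: none
Why: Partial reduction of the thioester and Horner–Wadsworth–Emmons olefination as in step 4.

Step 9
Reactants: 13 S-ethyl (2E,5S,7S,9S)-5,7,9-trimethylundec-2-enethioate
Product: 14 S-ethyl (3S,5S,7S,9S)-3,5,7,9-tetramethylundecanethioate
Conditions: MeMgBr, CuBr·SMe2 (1 mol%), (S,RP)-CpFe[C5H3(PPh2)CH(Me)PCy2] (1.2 mol%), t-BuOMe, −75 °C
Reagents that add atoms: methylmagnesium bromide, C[Mg]Br
Why: Fourth catalyst-controlled conjugate addition, setting the future C9' syn to C11'; all four descriptors read S here only because the thioester end outranks the alkyl end.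

Step 10
Reactants: 14 S-ethyl (3S,5S,7S,9S)-3,5,7,9-tetramethylundecanethioate
Product: 15 (3S,5S,7S,9S)-3,5,7,9-tetramethylundecan-1-ol
Conditions: LiAlH4, THF, 0 °C
Reagents that add atoms: none
Why: Hydride reduction of the thioester to the primary alcohol; no stereocentre is α to the carbonyl, so none can epimerise.

Step 11
Reactants: 15 (3S,5S,7S,9S)-3,5,7,9-tetramethylundecan-1-ol
Product: 16 (3S,5S,7S,9S)-3,5,7,9-tetramethylundecyl 4-methylbenzenesulfonate
Conditions: TsCl, Et3N, DMAP (cat.), CH2Cl2, 0 °C → rt
Reagents that add atoms: 4-methylbenzenesulfonyl chloride, Cc1ccc(cc1)S(=O)(=O)Cl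
Why: Sulfonylation of an unhindered primary alcohol; the tosylate is unbranched at its β-carbon and suited to the displacement that follows.

Step 12
Reactants: 16 (3S,5S,7S,9S)-3,5,7,9-tetramethylundecyl 4-methylbenzenesulfonate; 17 1-bromo-6-chlorohexane
Product: 19 (9R,11R,13S,15S)-1-chloro-9,11,13,15-tetramethylheptadecane, via (6-chlorohexyl)magnesium bromide 18 (not isolated)
Conditions: 17, Mg, THF, rt; then 16, Li2CuCl4 (5 mol%), THF, −20 °C → rt
Reagents that add atoms: none
Why: Magnesium inserts into the C–Br bond of 17 and leaves the C–Cl bond; copper-catalysed coupling of Grignard reagent 18 with the primary tosylate joins C6' to C7', and a primary chloride is not displaced under these conditions. The stereocentres are untouched; the descriptors change only because the CIP priorities shift.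

Step 13
Reactants: 19 (9R,11R,13S,15S)-1-chloro-9,11,13,15-tetramethylheptadecane
Product: 20 (9R,11R,13S,15S)-1-iodo-9,11,13,15-tetramethylheptadecane
Conditions: NaI, 2-butanone, reflux
Reagents that add atoms: sodium iodide, [Na+].[I-]
Why: Finkelstein exchange at a primary carbon, driven by precipitation of NaCl from the ketone solvent.

Step 14
Reactants: 20 (9R,11R,13S,15S)-1-iodo-9,11,13,15-tetramethylheptadecane; 21 1,1-dibromoprop-1-ene
Product: 23 (2Z,12R,14R,16S,18S)-3-bromo-12,14,16,18-tetramethylicos-2-ene, via alkylzinc iodide 22 (not isolated)
Conditions: Zn dust, LiCl, THF, 40 °C; then 21 (3 equiv), PdCl2[(Ph2PC6H4)2O] (3 mol%), THF, 0 °C → rt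
Reagents that add atoms: none
Why: Zinc inserts into the primary C–I bond to give 22; Negishi coupling with 21 occurs at the C–Br bond trans to methyl, which adds to zerovalent palladium faster for steric reasons, so the chain ends trans to methyl and the remaining bromine cis to it (2Z). Excess of the inexpensive dibromide and a wide-bite-angle diphosphine, which favours reductive elimination over β-hydride elimination, are meant to hold the reaction at mono-coupling.

Step 15
Reactants: 24 3,4-dimethoxycyclobut-3-ene-1,2-dione
Product: 25 4-hydroxy-2,3-dimethoxycyclobut-2-en-1-one (racemic)
Conditions: LiAlH(O-t-Bu)3 (1.1 equiv), THF, −78 → −20 °C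
Reagents that add atoms: none
Why: The hindered alkoxyaluminium hydride adds once to one of the two equivalent carbonyls of the symmetrical diester, and the resulting alkoxide is not reduced further at low temperature.

Step 16
Reactants: 25 4-hydroxy-2,3-dimethoxycyclobut-2-en-1-one
Product: 26 3-methoxycyclobut-3-ene-1,2-dione
Conditions: conc. HCl (cat.), CH2Cl2, rt
Reagents that add atoms: water, O
Why: Acid ionises the allylic carbinol to a cyclobutenyl cation stabilised by the distal methoxy group; water adds at that methoxy-bearing carbon and methanol is lost, which transposes the carbonyl and leaves C–H where the hydride was delivered (acid-catalysed hydrolytic allylic transposition). Product 26 is electrophilic and moisture-sensitive and is used freshly prepared.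

Step 17
Reactants: 23 (2Z,12R,14R,16S,18S)-3-bromo-12,14,16,18-tetramethylicos-2-ene; 26 3-methoxycyclobut-3-ene-1,2-dione
Product: 31 2-methoxy-5-methyl-6-[(9R,11R,13S,15S)-9,11,13,15-tetramethylheptadecyl]benzene-1,4-diol, via alkenyllithium 27 (not isolated), via hydroxycyclobutenone 28 (not isolated), via dienylketene 29 (not isolated), via cyclohexadienone 30 (not isolated)
Conditions: t-BuLi (2 equiv), Et2O, −78 °C; cannulated into 26, THF, −78 °C; aq. NH4Cl; crude 28, degassed toluene (0.01 M), 110 °C
Reagents that add atoms: none
Why: Bromine–lithium exchange on 23 proceeds with retention to give 27, which adds to the carbonyl of 26 that flanks the methoxy-bearing carbon, because the other carbonyl is deactivated as a vinylogous ester; this forms C1–C6 and fixes methoxy next to the future C1 oxygen. On heating, 28 undergoes thermal conrotatory 4π ring opening, and the preference of the hydroxyl donor for outward rotation turns the alkenyl group inward, cis to the ketene in 29. Ketene carbon C4 and alkene terminus C5 then join in a thermally allowed disrotatory 6π electrocyclisation that closes the six-membered carbocycle as 30, and enolisation of its C5–H gives aromatic 31. The closest known reaction type is the thermal ring expansion of 4-alkenyl-4-hydroxycyclobutenones, made from squaric acid derivatives, to hydroquinones. No stereocentre is created: the carbinol carbon of 28 and C5 of 30 are transient and both become sp2, so neither the epimer mixture of 28 nor the alkene geometry affects the product. The step needs site-selective carbonyl addition and outward rotation of hydroxyl, and both are inherent in the 3-methoxycyclobutenone. The methyl on C5 lies inside during closure, unlike the hydrogen of the common 1-cycloalkenyl cases, but the ketene terminus is sp-hybridised and has no inside substituent to meet it, so the penalty should be modest and is answered by longer heating, since ring opening is reversible.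

Step 18
Reactants: 31 2-methoxy-5-methyl-6-[(9R,11R,13S,15S)-9,11,13,15-tetramethylheptadecyl]benzene-1,4-diol
Product: 32 2-methoxy-5-methyl-6-[(9R,11R,13S,15S)-9,11,13,15-tetramethylheptadecyl]cyclohexa-2,5-diene-1,4-dione (CNP0330767.1)
Conditions: Ag2O, Na2SO4, Et2O, rt
Reagents that add atoms: none
Why: Two-electron oxidation of an electron-rich hydroquinone by Ag2O; the conditions are neutral and heterogeneous, so the methoxyquinone meets no nucleophile.

## Compound list

1 | 2-(diethoxyphosphoryl)acetic acid | CCOP(=O)(CC(=O)O)OCC | starting material
2 | S-ethyl 2-(diethoxyphosphoryl)ethanethioate | CCOP(=O)(CC(=O)SCC)OCC | intermediate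
3 | (2E)-pent-2-enoic acid | CC/C=C/C(=O)O | starting material
4 | S-ethyl (2E)-pent-2-enethioate | CC/C=C/C(=O)SCC | intermediate
5 | S-ethyl (3S)-3-methylpentanethioate | CC[C@H](C)CC(=O)SCC | intermediate
6 | (3S)-3-methylpentanal | CC[C@H](C)CC=O | intermediate
7 | S-ethyl (2E,5S)-5-methylhept-2-enethioate | CC[C@H](C)C/C=C/C(=O)SCC | intermediate
8 | S-ethyl (3S,5S)-3,5-dimethylheptanethioate | CC[C@H](C)C[C@H](C)CC(=O)SCC | intermediate
9 | (3S,5S)-3,5-dimethylheptanal | CC[C@H](C)C[C@H](C)CC=O | intermediate
10 | S-ethyl (2E,5S,7S)-5,7-dimethylnon-2-enethioate | CC[C@H](C)C[C@H](C)C/C=C/C(=O)SCC | intermediate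
11 | S-ethyl (3S,5S,7S)-3,5,7-trimethylnonanethioate | CC[C@H](C)C[C@H](C)C[C@H](C)CC(=O)SCC | intermediate
12 | (3S,5S,7S)-3,5,7-trimethylnonanal | CC[C@H](C)C[C@H](C)C[C@H](C)CC=O | intermediate
13 | S-ethyl (2E,5S,7S,9S)-5,7,9-trimethylundec-2-enethioate | CC[C@H](C)C[C@H](C)C[C@H](C)C/C=C/C(=O)SCC | intermediate
14 | S-ethyl (3S,5S,7S,9S)-3,5,7,9-tetramethylundecanethioate | CC[C@H](C)C[C@H](C)C[C@H](C)C[C@H](C)CC(=O)SCC | intermediate
15 | (3S,5S,7S,9S)-3,5,7,9-tetramethylundecan-1-ol | CC[C@H](C)C[C@H](C)C[C@H](C)C[C@H](C)CCO | intermediate
16 | (3S,5S,7S,9S)-3,5,7,9-tetramethylundecyl 4-methylbenzenesulfonate | CC[C@H](C)C[C@H](C)C[C@H](C)C[C@H](C)CCOS(=O)(=O)c1ccc(C)cc1 | intermediate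
17 | 1-bromo-6-chlorohexane | ClCCCCCCBr | starting material
18 | (6-chlorohexyl)magnesium bromide | ClCCCCCC[Mg]Br | intermediate
19 | (9R,11R,13S,15S)-1-chloro-9,11,13,15-tetramethylheptadecane | CC[C@H](C)C[C@H](C)C[C@H](C)C[C@H](C)CCCCCCCCCl | intermediate
20 | (9R,11R,13S,15S)-1-iodo-9,11,13,15-tetramethylheptadecane | CC[C@H](C)C[C@H](C)C[C@H](C)C[C@H](C)CCCCCCCCI | intermediate
21 | 1,1-dibromoprop-1-ene | CC=C(Br)Br | starting material
22 | [(9R,11R,13S,15S)-9,11,13,15-tetramethylheptadecyl]zinc iodide | CC[C@H](C)C[C@H](C)C[C@H](C)C[C@H](C)CCCCCCCC[Zn]I | intermediate
23 | (2Z,12R,14R,16S,18S)-3-bromo-12,14,16,18-tetramethylicos-2-ene | CC[C@H](C)C[C@H](C)C[C@H](C)C[C@H](C)CCCCCCCC/C(Br)=C/C | intermediate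
24 | 3,4-dimethoxycyclobut-3-ene-1,2-dione | COC1=C(OC)C(=O)C1=O | starting material
25 | 4-hydroxy-2,3-dimethoxycyclobut-2-en-1-one (racemic) | COC1=C(OC)C(O)C1=O | intermediate
26 | 3-methoxycyclobut-3-ene-1,2-dione | COC1=CC(=O)C1=O | intermediate
27 | [(2E,12R,14R,16S,18S)-12,14,16,18-tetramethylicos-2-en-3-yl]lithium (lithium cis to the C1 methyl) | CC[C@H](C)C[C@H](C)C[C@H](C)C[C@H](C)CCCCCCCC/C([Li])=C/C | intermediate
28 | 4-hydroxy-3-methoxy-4-[(2Z,12R,14R,16S,18S)-12,14,16,18-tetramethylicos-2-en-3-yl]cyclobut-2-en-1-one (both epimers at ring C4) | CC[C@H](C)C[C@H](C)C[C@H](C)C[C@H](C)CCCCCCCC/C(=C/C)C1(O)C(OC)=CC1=O | intermediate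
29 | (3Z,5Z)-4-hydroxy-3-methoxy-5-[(9R,11R,13S,15S)-9,11,13,15-tetramethylheptadecyl]hepta-1,3,5-trien-1-one | CC[C@H](C)C[C@H](C)C[C@H](C)C[C@H](C)CCCCCCCC/C(=C/C)/C(O)=C(OC)\C=C=O | intermediate
30 | 4-hydroxy-3-methoxy-6-methyl-5-[(9R,11R,13S,15S)-9,11,13,15-tetramethylheptadecyl]cyclohexa-2,4-dien-1-one (both epimers at ring C6) | CC[C@H](C)C[C@H](C)C[C@H](C)C[C@H](C)CCCCCCCCC1=C(O)C(OC)=CC(=O)C1C | intermediate
31 | 2-methoxy-5-methyl-6-[(9R,11R,13S,15S)-9,11,13,15-tetramethylheptadecyl]benzene-1,4-diol | CC[C@H](C)C[C@H](C)C[C@H](C)C[C@H](C)CCCCCCCCc1c(C)c(O)cc(OC)c1O | intermediate
32 | 2-methoxy-5-methyl-6-[(9R,11R,13S,15S)-9,11,13,15-tetramethylheptadecyl]cyclohexa-2,5-diene-1,4-dione | CC[C@H](C)C[C@H](C)C[C@H](C)C[C@H](C)CCCCCCCCC1=C(C)C(=O)C=C(OC)C1=O | target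

## Step count and least certain steps

Total step count: 18. Longest linear sequence: 15 steps (steps 2 to 14, then 17 and 18, from acid 3).

**Step 17 (key step).** Two things are most likely to go wrong.
- The alkenyllithium may attack the methoxy-bearing carbon (addition–elimination with loss of methoxide) or the vinylogous ester carbonyl instead of the ketone-like carbonyl. The dione is small and electrophilic at three carbons, and the nucleophile is hindered at its α-carbon.
- The 6π closure may be slow because the C5 methyl points inward. The reversibly formed ketene would then be drained by dimerisation or, after the minor inward rotation of hydroxyl, by lactonisation.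

The fallback sets out from iodide 20 and comes back at target 32. Iodine–lithium exchange on 20 (t-BuLi, Et2O, −78 °C) and carboxylation with CO2 should give (10R,12R,14S,16S)-10,12,14,16-tetramethyloctadecanoic acid F1. Purchased 2-methoxy-5-methylphenol F2 is oxidised at its free para position with (KSO3)2NO to 2-methoxy-5-methylcyclohexa-2,5-diene-1,4-dione F3. Silver-catalysed persulfate decarboxylation of F1 (AgNO3, (NH4)2S2O8, MeCN/H2O, 65 °C) in the presence of F3 generates the primary C1' radical, which should add to C6 of F3, the free position on the double bond not deactivated by methoxy; reoxidation gives 32. Some C3 isomer must be expected and separated, which is why this radical alkylation is the reserve and not the plan.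

**Step 14.** The coupling may run on to the second C–Br bond, or the alkylpalladium intermediate may undergo β-hydride elimination and end in reduction. The product is itself an alkenyl bromide, and primary alkylzinc reagents carry β-hydrogens. The fallback sets out from zinc reagent 22 and comes back at alkenyllithium 27 inside step 17. Reagent 22 is coupled with purchased 1,1-dichloroprop-1-ene F4 under PdCl2[(Ph2PC6H4)2O]; mono-alkylation of geminal dichloroalkenes is trans-selective and stops cleanly because the second C–Cl bond is far less reactive. This gives (2Z,12R,14R,16S,18S)-3-chloro-12,14,16,18-tetramethylicos-2-ene F5. Reductive lithiation of F5 with lithium metal and catalytic 4,4'-di-tert-butylbiphenyl (THF, −78 °C) then gives 27; any loss of alkene geometry at the radical stage is without consequence, since both geometries lead to 31.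

**Step 12.** Magnesium insertion into 17 may not distinguish fully between bromide and chloride, or the Grignard reagent may couple with its own halide, so that the tosylate meets a mixture of nucleophiles; the displacement itself may also be slow. The fallback sets out from tosylate 16 and comes back at chloride 19. Displacement with PhSO2Na (DMF, 80 °C) gives {[(3S,5S,7S,9S)-3,5,7,9-tetramethylundecyl]sulfonyl}benzene F6. Its α-lithio derivative (n-BuLi, THF, −78 °C) is alkylated by 17 at the C–Br bond to give {[(9S,11S,13S,15S)-1-chloro-9,11,13,15-tetramethylheptadecan-7-yl]sulfonyl}benzene F7 as a mixture of C7 epimers (the chain descriptors change only because sulfur alters CIP priorities). Reductive desulfonylation (Na(Hg), Na2HPO4, MeOH, −20 °C) removes the sulfonyl group and the C7 stereocentre with it, giving 19.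

## Further compounds

F1 | step 17 | (10R,12R,14S,16S)-10,12,14,16-tetramethyloctadecanoic acid | CC[C@H](C)C[C@H](C)C[C@H](C)C[C@H](C)CCCCCCCCC(=O)O
F2 | step 17 | 2-methoxy-5-methylphenol (purchased) | COc1ccc(C)cc1O
F3 | step 17 | 2-methoxy-5-methylcyclohexa-2,5-diene-1,4-dione | COC1=CC(=O)C(C)=CC1=O
F4 | step 14 | 1,1-dichloroprop-1-ene (purchased) | CC=C(Cl)Cl
F5 | step 14 | (2Z,12R,14R,16S,18S)-3-chloro-12,14,16,18-tetramethylicos-2-ene | CC[C@H](C)C[C@H](C)C[C@H](C)C[C@H](C)CCCCCCCC/C(Cl)=C/C
F6 | step 12 | {[(3S,5S,7S,9S)-3,5,7,9-tetramethylundecyl]sulfonyl}benzene | CC[C@H](C)C[C@H](C)C[C@H](C)C[C@H](C)CCS(=O)(=O)c1ccccc1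
F7 | step 12 | {[(9S,11S,13S,15S)-1-chloro-9,11,13,15-tetramethylheptadecan-7-yl]sulfonyl}benzene (both C7 epimers) | CC[C@H](C)C[C@H](C)C[C@H](C)C[C@H](C)CC(CCCCCCCl)S(=O)(=O)c1ccccc1
A1 | alternative 1 | 1-tert-butyl 11-methyl (3S,5S,7R,9R)-3,5,7,9-tetramethylundecanedioate | COC(=O)C[C@H](C)C[C@H](C)C[C@H](C)C[C@H](C)CC(=O)OC(C)(C)C
A2 | alternative 1 | 1-tert-butyl 11-methyl (2E,5S,7R,9E)-5,7-dimethylundeca-2,9-dienedioate | COC(=O)/C=C/C[C@H](C)C[C@H](C)C/C=C/C(=O)OC(C)(C)C
A3 | alternative 2 | (2S,4S,6S,8S)-2,4,6,8-tetramethyldecan-1-ol | CC[C@H](C)C[C@H](C)C[C@H](C)C[C@H](C)CO
A4 | alternative 2 | propene | CC=C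
A5 | alternative 2 | diethylzinc | CC[Zn]CC
A6 | alternative 3 | 3,4,4-trimethoxycyclohexa-2,5-dien-1-one | COC1=CC(=O)C=CC1(OC)OC
A7 | alternative 3 | trans-3,4,4-trimethoxy-6-methyl-5-[(9R,11R,13S,15S)-9,11,13,15-tetramethylheptadecyl]cyclohex-2-en-1-one (ring centres transient) | CC[C@H](C)C[C@H](C)C[C@H](C)C[C@H](C)CCCCCCCCC1C(C)C(=O)C=C(OC)C1(OC)OC
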